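the same everywhere: D 0.190 M

| flask | L | time | remark |
|---|---|---|---|
| autumn | 0.38 M | 1.0 min | everything together in a closed stirred flask, run for 1.0 min |
| spring | 0.38 M |  | a single well-mixed tank run continuously and read at steady state, 1.0 min in it on average |
| dusk | 0.38 M |  | one stirred flow tank at steady state, fed with the mixture as stated, mean residence time 10.0 min |
| winter | 0.38 M (fed, over 0.800 min) | 1.0 min | all but L at the start; L goes in evenly over 0.800 min, the run ends at 1.0 min |

    L ⇌ Z (K1 = 15, k1 = 0.0056 s⁻¹)
    L + D → L.D (k2 = 0.88 M⁻¹ s⁻¹)
    L ⇌ Q (K3 = 0.58, k3 = 0.0019 s⁻¹)
    L ⇌ G (K4 = 0.17, k4 = 0.030 s⁻¹)

* order of the set-ups by the share of G in all that became G or Q, at the outlet or at the end, highest first (autumn / spring / dusk / winter)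
* share of G in all that became G or Q, at the outlet or at the end, autumn
* share of G in all that became G or Q, at the outlet or at the end, spring
* share of G in all that became G or Q, at the outlet or at the end, dusk
* share of G in all that became G or Q, at the outlet or at the end, winter

- the stated concentrations are those of everything mixed, before any reaction; amounts are the same in each set-up
- the feed brings no volume worth counting
- run time (autumn): 1.0 min

- Time was my common measure for the constants. By its own step alone, with both ways together, L and G relaxed with a half-life of 0.0560 min, and L and Q with 2.23 min.
- I solved two extremes first. With no back runs (kinetic control), G and Q grew as their forward constants, and the share of G was 94.0%. With both steps at equilibrium (thermodynamic control), the share was 22.7%.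
- The runs of about a minute lay between these. G had time to relax, but Q did not.
- So G stood at its equilibrium constant times [L], while Q grew at its forward constant times [L]. The first constant over the second gave 1.49 min. I called this θ, the crossover time: the stay at steady [L] after which Q equals G. A stay t then gives a share of θ/(θ+t).
- For autumn, with t as the run time, this gave 59.9%. This took [L] as steady, but at the charged [D], step 2 by itself gave L a half-life of 0.069 min, so I held this figure as rough.
- In winter, L entered evenly over 0.800 min, so I took 0.600 min as its mean stay, counted on the feed. That gave 71.3%.
- In a tank with mean stay τ, each product balances at [L] times K·τ/(τ+K/k), with K and k from its own step. [L] cancelled in the share, so D did not enter it. Spring came to 62.0%.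
- Dusk came to 30.5%. Its stay outlasted the relaxation of Q, so the back run from Q counted there.
- My order was winter > spring > autumn > dusk.
- The forecast reasoned that “G equilibrates with L within seconds”. It gave winter > spring > autumn > dusk, with autumn 53.5% (50% to 57%), spring 62%, dusk 30.5% and winter 68% (63% to 72%). My autumn and winter figures stood above its central values.
- The simulation gave winter > spring > autumn > dusk: autumn 56.1%, spring 62.0%, dusk 30.5%, winter 71.7%. Each lay inside the forecast's range.
- In dusk, the backward run from G to L was the main reason for the low share: that tank gave 97.9% without it, against 30.5% with it. That backward run held G near equilibrium with L in dusk, and θ rests on such a hold. For winter left until 10.0 min, θ with the stay counted from the feed as before gave 13.4%, and the simulation stood at 15.3%.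

(The numbers come from no measurement; the flask was simulated.)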